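(The data were generated by integration with constants of no real substance.)

The oak run stands flat: D reads 10.9% at 0.500 d and 10.3% at 2.50 d, against a scatter of 0.5 percentage points.

all flasks: L 0.81 M
- birch: E 0.49 M; run made earlier
- oak: E 1.6 M; run made earlier
- grey: E 2.03 M; time 2.5 d
- ochre: E 1.62 M; time 2.5 d
- green: E 0.810 M; time 2.5 d

| run | time / d | D / % | Z / % |
|---|---|---|---|
| birch | 0.208 | 23.8 | 13.4 |
| birch | 0.625 | 23.4 | 15.0 |
| birch | 1.25 | 23.1 | 16.0 |
| birch | 1.67 | 22.4 | 15.1 |
| birch | 2.50 | 23.0 | 15.2 |
| oak | 0.500 | 10.9 | 38.9 |
| oak | 1.04 | 10.7 | 39.0 |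
| oak | 1.67 | 10.1 | 37.8 |
| oak | 2.08 | 10.7 | 37.8 |
| oak | 2.50 | 10.3 | 38.7 |

(standard deviation of a reading: 0.5 percentage points)



1. which of these holds the largest part of the L at the end of grey (L / Q / G / D / Z)
2. which of these holds the largest part of the L at the end of ochre (L / Q / G / D / Z)
3. which of these holds the largest part of the L at the end of green (L / Q / G / D / Z)
4. how much D is there at the end of green, in percent of the L charged

I read a flat flask as a bill. I carry the E budget, 100% for green, the E charged per L charged, [E]/[L] at the start. If the E has reacted, the budget equals D, plus two E for each Z, 3 for each Q and 4 for each G, all in percent of the L charged. In oak the budget is 198%, and the last readings of D and Z pay 87.7% of it, so, if the E has reacted, about 110% sits in Q and G, which nobody read. The bill counts E, not L.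

The forecast gives Q for grey, Z for ochre and L for green, with D in green at 22.7% and L near 42, holding that “irreversible consecutive additions fit both runs”.

The flasks give Q, Z and, for green, Z: of the five species asked about, Z stands highest at 27.3%, L is at 7.78% and D at 22.7%, while the other product J, each of which holds two L, accounts for 34.8% of the L charged.

    L + E → D (k = 0.728 M⁻¹ h⁻¹)
    E + D → Z (k = 1.17 M⁻¹ h⁻¹)
    E + Z → Q (k = 0.408 M⁻¹ h⁻¹)
    E + Q → G (k = 0.144 M⁻¹ h⁻¹)
    2 L → J (k = 0.0982 M⁻¹ h⁻¹)

In green E is the limiting reagent, at 0% of its charge by the end, and the bill comes to >99.9% against the budget of 100%. At 0.0314 d in green, the turning of L + E into D uses E 1.9 times as fast as the turning of E + D into Z, the half-lives of E by these steps being 0.077 d and 0.14 d, and by the end the net turnover of the first step is 57.4% of the L charged. In the same flask as green but with 0.49 M of L, the budget is 165% and the bill comes to 165%.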